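The route rests on the C3–C11 bond, which is common to the cyclopentane (C3–C14–C13–C12–C11) and the seven-membered ring (C3–C4–C5–C6–C7–C10–C11) and lies next to the C4 ketone: the imprint of a 1,2-shift of C11 from C4 to C3. One semipinacol rearrangement of a decalin should therefore contract ring A, expand ring B, create the quaternary stereocentre C3 and unmask the C4 ketone and C2 (as CH2OH). Its precursor is a trans-fused decalin carrying the axial angular C4 hydroxyl, an equatorial spiro-epoxide oxygen at C3, the axial C13 isopropenyl group and the C7 side chain CMe2CH2CO2Me. The bicyclo[3.3.1]nonane-trione is closed afterwards through C5–C9 and C1–C2.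

Key step: step 14

Remarks.
(a) All intermediates carry the target numbering: ring A = C3–C4–C11–C12–C13–C14 (C12 gem-dimethyl), ring B = C4–C5–C6–C7–C10–C11, side chain on C7 = C8(CH3)2–C1H2–C9O2CH3. "Top" is the decalin face on which C10 leaves C11; C11–H is on the bottom face.
(b) The enantiomer of the oxazaborolidinium catalyst in step 5 is chosen so that 8 is formed as drawn.
(c) Two points of the decalin plan were redesigned. Electrophilic oxygenation of the C3 enolate at C4 is expected from the face of C11–H (cis fusion), so the trans C4–O bond is made by inversion at C4 (steps 5–7). The C7 side chain must be cis to C11–H, which only a hydrogenation directed by the C4 hydroxyl should deliver (step 9); this is done before the isopropenyl group is present.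

Step 1
Reactants: 1 methyl 3,3-dimethylpent-4-enoate
Product: 2 methyl 3,3-dimethyl-4-oxopentanoate
Conditions: PdCl2 (10 mol %), CuCl, O2 (1 atm), DMF/H2O 7:1, 23 °C
Reagents that add atoms: water, O
Why: Tsuji–Wacker oxidation: Markovnikov hydroxypalladation and β-hydride elimination turn the terminal vinyl group into the methyl ketone, and the quaternary neighbour excludes double-bond migration.

Step 2
Reactants: 2 methyl 3,3-dimethyl-4-oxopentanoate
Product: 3 methyl 3,3-dimethyl-4-(trifluoromethylsulfonyloxy)pent-4-enoate
Conditions: KN(SiMe3)2, THF, −78 °C; N-(5-chloro-2-pyridyl)triflimide, −78 °C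
Reagents that add atoms: N-(5-chloro-2-pyridyl)bis(trifluoromethanesulfonimide), FC(F)(F)S(=O)(=O)N(c1ccc(Cl)cn1)S(=O)(=O)C(F)(F)F
Why: Enol triflate formation: the ketone can enolise only toward its methyl group (the other α-carbon is quaternary), and the potassium enolate should be O-sulfonylated at −78 °C faster than it adds to the ester.

Step 3
Reactants: 3 methyl 3,3-dimethyl-4-(trifluoromethylsulfonyloxy)pent-4-enoate
Product: 4 methyl 3,3-dimethyl-4-methylidenehex-5-enoate (2-substituted butadiene)
Conditions: tributyl(vinyl)stannane, Pd(PPh3)4 (5 mol %), LiCl, THF, 65 °C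
Reagents that add atoms: tributyl(vinyl)stannane, C=C[Sn](CCCC)(CCCC)CCCC
Why: Stille coupling of the alkenyl triflate with the vinylstannane (chloride-assisted oxidative addition to zerovalent palladium) gives the diene.

Step 4
Reactants: 5 4,4-dimethylcyclohex-2-en-1-one
Product: 7 2-bromo-4,4-dimethylcyclohex-2-en-1-one, via dibromide 6 (not isolated)
Conditions: Br2, CH2Cl2, 0 °C; then Et3N, 0 → 23 °C
Reagents that add atoms: bromine, BrBr
Why: Bromine adds to the enone and triethylamine removes the acidic α-hydrogen with loss of the β-bromide (E1cB), the standard route to 2-bromo enones.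

Step 5
Reactants: 7 2-bromo-4,4-dimethylcyclohex-2-en-1-one; 4 methyl 3,3-dimethyl-4-methylidenehex-5-enoate
Product: 8 cis-fused bromo-octalone (C3 ketone; C4–Br and C11–H both on the bottom face; C6=C7; side chain on C7)
Conditions: o-tolyl oxazaborolidine from diphenylprolinol (20 mol %, the enantiomer that gives 8), AlBr3 (16 mol %), CH2Cl2, −40 °C
Reagents that add atoms: none
Why: Asymmetric Diels–Alder reaction under chiral oxazaborolidinium catalysis: the diene terminus next to its substituted carbon bonds to the enone β-carbon C11 ("para" orientation, so the side chain sits on C7), suprafacial addition makes the fusion cis (Br on C4 syn to H on C11), and the shielded enone face fixes the absolute configuration of C11, which is carried to the target.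

Step 6
Reactants: 8 cis-fused bromo-octalone
Product: 10 C3–C4 epoxide with oxygen on the top face (trans to C11–H; ring fusion now trans), via bromohydrin 9 (not isolated)
Conditions: K[HB(s-Bu)3] (K-Selectride), THF, −78 → 23 °C
Reagents that add atoms: none
Why: Hydride reduction then intramolecular Williamson-type epoxide closure: in the favoured cis-decalin conformer bromine is axial and the axial face of C3 is covered by the axial C10 methylene, so the bulky hydride should enter equatorially and the resulting axial alkoxide, antiperiplanar to C4–Br, displaces it with inversion, which places the oxygen on C4 trans to H11 and makes the ring fusion trans.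

Step 7
Reactants: 10 C3–C4 epoxide
Product: 11 trans-decalin diol (C4–OH axial on the top face; C3–OH axial on the bottom face; C6=C7)
Conditions: HClO4 (cat.), THF/H2O 3:1, 0 → 23 °C
Reagents that add atoms: water, O
Why: Acid-catalysed epoxide hydrolysis under Fürst–Plattner control: water attacks C3 axially from the face of H11 (trans-diaxial opening, as with ring-fusion epoxides of trans-decalins and steroids), so the tertiary C4–O bond and its configuration are retained.

Step 8
Reactants: 11 trans-decalin diol
Product: 12 trans-fused α-hydroxy ketone (C3 ketone; C4–OH top; C6=C7)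
Conditions: IBX, DMSO, 23 °C
Reagents that add atoms: none
Why: IBX oxidises the secondary C3 hydroxyl to the ketone without cleaving the glycol and leaves the tertiary C4 hydroxyl as the only hydroxyl for the directed hydrogenation.

Step 9
Reactants: 12 trans-fused α-hydroxy ketone
Product: 13 saturated ketol (C7–H top; C7 side chain on the bottom face, cis to C11–H)
Conditions: H2 (1 atm), [Ir(cod)(PCy3)(py)]PF6 (5 mol %), CH2Cl2, 23 °C
Reagents that add atoms: none
Why: Hydroxyl-directed hydrogenation: the axial tertiary C4–OH, homoallylic to C6=C7 (the terpinen-4-ol pattern), binds the cationic iridium catalyst and both hydrogens should be delivered to the top face, giving the C7 epimer that undirected hydrogenation or equilibration would not favour; no other alkene is present at this stage.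

Step 10
Reactants: 13 saturated ketol
Product: 14 α'-hydroxy enone (C3 ketone; C13=C14; C4–OH top)
Conditions: IBX, DMSO/toluene, 70 °C
Reagents that add atoms: none
Why: IBX dehydrogenation of the ketone introduces the C13=C14 double bond; only C14 bears α-hydrogens, so the regiochemistry is unambiguous.

Step 11
Reactants: 14 α'-hydroxy enone
Product: 16 isopropenyl ketol (C13 isopropenyl axial on the bottom face; C3 ketone; C4–OH top), via bis-silyl enol ether 15 (not isolated)
Conditions: CH2=C(CH3)MgBr, CuBr·SMe2 (20 mol %), Me3SiCl, THF, −78 → −40 °C; then 1 M HCl, 0 °C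
Reagents that add atoms: isopropenylmagnesium bromide, C=C(C)[Mg]Br
Why: Copper-catalysed, Me3SiCl-accelerated conjugate addition: the trans-fused enone should be attacked axially at C13, anti to the axial C12 methyl and trans to the equatorial C10, which places the isopropenyl group axial and cis to H11; acid work-up cleaves both silyl groups.

Step 12
Reactants: 16 isopropenyl ketol
Product: 17 allylic alcohol (C3 exocyclic methylidene; C4–OH top)
Conditions: Zn, CH2Br2, TiCl4, THF/CH2Cl2, 0 → 23 °C
Reagents that add atoms: dibromomethane, BrCBr
Why: Lombardo methylenation: the non-basic zinc–titanium methylene reagent olefinates hindered, enolisable ketones in the presence of a free hydroxyl and avoids base-induced α-ketol rearrangement; the ester is left untouched.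

Step 13
Reactants: 17 allylic alcohol
Product: 18 spiro-epoxy alcohol (trans-decalin; C4–OH axial; epoxide C3–O equatorial on the top face; epoxide CH2 axial)
Conditions: VO(acac)2 (5 mol %), t-BuOOH, CH2Cl2, 0 → 23 °C
Reagents that add atoms: tert-butyl hydroperoxide, CC(C)(C)OO
Why: Hydroxyl-directed epoxidation: the axial allylic C4–OH delivers oxygen to the alkene face syn to itself, so the new C3–O bond is equatorial and the CH2 axial; the isopropenyl group has no directing hydroxyl and should not be epoxidised, and it screens the opposite face.

Step 14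
Reactants: 18 spiro-epoxy alcohol
Product: 19 hydroazulenone (C4 ketone in the seven-membered ring; quaternary C3 bearing CH2OH; cyclopentane C3–C14–C13–C12–C11)
Conditions: BF3·OEt2, CH2Cl2, −78 °C; Et3N quench at −78 °C
Reagents that add atoms: none
Why: BF3 binds the epoxide oxygen and, as the C3–O bond ionises, the antiperiplanar C4–C11 σ bond shifts to C3 in a concerted suprafacial 1,2-migration while the C4 carbinol collapses to the ketone; this is the semipinacol rearrangement of tertiary 2,3-epoxy alcohols, the reaction type known for decalin-to-hydroazulene shifts. The cyclopentane closes by ring contraction of ring A (the migrating bond displaces oxygen at C3 from the rear, a σ-bond participation and not an exo or endo cyclisation), and the seven-membered ring closes by the matching one-carbon expansion of ring B, both through the single new bond C3–C11. The one new stereocentre, quaternary C3, is set with inversion by the epoxide configuration from step 13, and C11 migrates with retention. The step needs C11 to migrate in preference to C5 and to external opening of the epoxide: in the chair of ring A only C4–C11 is anti to the equatorial C3–O bond (C4–C5 and C4–OH are gauche), and C11 is also the more substituted terminus. Low temperature and a cold amine quench should protect the isopropenyl group and keep the β-hydroxy ketone from retro-aldol cleavage.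

Step 15
Reactants: 19 hydroazulenone
Product: 20 tert-butyldimethylsilyl ether of 19 (C2–OTBS)
Conditions: TBSCl, imidazole, DMF, 23 °C
Reagents that add atoms: tert-butyldimethylsilyl chloride, CC(C)(C)[Si](C)(C)Cl
Why: Silylation of the neopentyl primary alcohol; the ether blocks retro-aldol loss of formaldehyde in the basic steps that follow.

Step 16
Reactants: 20 silyl ether
Product: 21 tricyclic β-diketone (C5–C9 bond closed; C4 and C9 ketones; C5–H)
Conditions: KOt-Bu, THF, 0 → 23 °C; then 1 M HCl
Reagents that add atoms: none
Why: Dieckmann-type intramolecular Claisen acylation: the ketone enolises only toward C5 (C3 is quaternary), C5 attacks the C9 ester in a 6-(enolexo)-exo-trig closure that is possible only on the face carrying the C7 side chain (which fixes C5), and deprotonation of the β-diketone drives the equilibrium.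

Step 17
Reactants: 21 tricyclic β-diketone; 22 geranyl bromide
Product: 23 C5-geranyl diketone (C2–OTBS)
Conditions: LiN(SiMe3)2, THF, −78 °C; 22, DMPU, −78 → 0 °C
Reagents that add atoms: none
Why: C-alkylation of the lithium β-diketonate with an allylic bromide (SN2): C5 is the most acidic position and a bridgehead, so the geranyl group can only take the exo position and the E double bond is untouched.

Step 18
Reactants: 23 C5-geranyl diketone
Product: 24 primary alcohol (C2–OH)
Conditions: HF·pyridine, pyridine, THF, 0 → 23 °C
Reagents that add atoms: none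
Why: Fluoride-mediated desilylation under buffered acidic conditions, which should spare the retro-Claisen-prone 2,2-disubstituted 1,3-diketone, the β-hydroxy ketone and the alkenes.

Step 19
Reactants: 24 primary alcohol
Product: 25 aldehyde (C2 formyl on quaternary C3)
Conditions: Dess–Martin periodinane, NaHCO3, CH2Cl2, 0 → 23 °C
Reagents that add atoms: none
Why: Dess–Martin oxidation of the primary alcohol under buffered, non-nucleophilic conditions; the non-enolisable β-keto aldehyde is used at once.

Step 20
Reactants: 25 aldehyde
Product: 26 aldol (C1–C2 bond closed; C2 carbinol as either epimer; C1–H bridgehead)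
Conditions: LiTMP (lithium 2,2,6,6-tetramethylpiperidide), THF, −78 °C; AcOH quench at −78 °C
Reagents that add atoms: none
Why: Intramolecular aldol addition, the way bicyclo[3.3.1]nonane-triones of this family are closed before oxidation: C1 is the only enolisable carbon left, the hindered amide should deprotonate it without adding to the aldehyde, and the 6-(enolendo)-exo-trig closure onto the nearby C2 aldehyde fixes C1 through the bridge; the C2 configuration is irrelevant and the cold quench prevents retro-aldol.

Step 21
Reactants: 26 aldol
Product: 27 trione (C2, C4 and C9 ketones; C1–H bridgehead)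
Conditions: Dess–Martin periodinane, NaHCO3, CH2Cl2, 23 °C
Reagents that add atoms: none
Why: Dess–Martin oxidation of the secondary β-hydroxy ketone gives the non-enolisable 2,4,9-trione under neutral conditions that avoid retro-aldol and retro-Claisen cleavage.

Step 22
Reactants: 27 trione; 28 benzoyl chloride
Product: 29 CNP0110731.1 (target)
Conditions: LiTMP, THF, −78 °C; 28, −78 → −40 °C
Reagents that add atoms: none
Why: Bridgehead deprotonation and C-acylation: C1–H, flanked by the C2 and C9 carbonyls, is removed by the hindered amide to a pyramidal bridgehead carbanion that cannot O-acylate (anti-Bredt) and is benzoylated on carbon with retention, as in bridgehead acylations of bicyclo[3.3.1]nonane-triones.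

Compound list

1 | methyl 3,3-dimethylpent-4-enoate | C=CC(C)(C)CC(=O)OC | starting material
2 | methyl 3,3-dimethyl-4-oxopentanoate | CC(=O)C(C)(C)CC(=O)OC | intermediate
3 | methyl 3,3-dimethyl-4-(trifluoromethylsulfonyloxy)pent-4-enoate | C=C(OS(=O)(=O)C(F)(F)F)C(C)(C)CC(=O)OC | intermediate
4 | methyl 3,3-dimethyl-4-methylidenehex-5-enoate | C=CC(=C)C(C)(C)CC(=O)OC | intermediate
5 | 4,4-dimethylcyclohex-2-en-1-one | CC1(C)CCC(=O)C=C1 | starting material
6 | trans-2,3-dibromo-4,4-dimethylcyclohexan-1-one (racemic) | O=C1CCC(C)(C)[C@H](Br)[C@H]1Br | intermediate (not isolated)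
7 | 2-bromo-4,4-dimethylcyclohex-2-en-1-one | O=C1CCC(C)(C)C=C1Br | intermediate
8 | cis-fused bromo-octalone: methyl 3-(4a-bromo-8,8-dimethyl-5-oxo-1,4,4a,5,6,7,8,8a-octahydronaphthalen-2-yl)-3-methylbutanoate, Br and 8a-H cis | COC(=O)CC(C)(C)C1=CC[C@]2(Br)C(=O)CCC(C)(C)[C@@H]2C1 | intermediate
9 | bromohydrin: C3–OH trans-diaxial to C4–Br, Br cis to C11–H | COC(=O)CC(C)(C)C1=CC[C@]2(Br)[C@H](O)CCC(C)(C)[C@@H]2C1 | intermediate (not isolated)
10 | C3–C4 epoxide, oxygen trans to C11–H | COC(=O)CC(C)(C)C1=CC[C@]23O[C@@H]3CCC(C)(C)[C@@H]2C1 | intermediate
11 | trans-decalin diol: C4–OH trans to C11–H, C3–OH cis to C11–H, C6=C7 | COC(=O)CC(C)(C)C1=CC[C@@]2(O)[C@@H](O)CCC(C)(C)[C@@H]2C1 | intermediate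
12 | trans-fused α-hydroxy ketone: C3 ketone, C4–OH trans to C11–H, C6=C7 | COC(=O)CC(C)(C)C1=CC[C@@]2(O)C(=O)CCC(C)(C)[C@@H]2C1 | intermediate
13 | saturated ketol: C7 side chain cis to C11–H | COC(=O)CC(C)(C)[C@H]1CC[C@@]2(O)C(=O)CCC(C)(C)[C@@H]2C1 | intermediate
14 | α'-hydroxy enone: C13=C14 | COC(=O)CC(C)(C)[C@H]1CC[C@@]2(O)C(=O)C=CC(C)(C)[C@@H]2C1 | intermediate
15 | bis(trimethylsilyl) derivative: C3 silyl enol ether (C3=C14), C4–OSiMe3, C13 isopropenyl | C=C(C)[C@@H]1C=C(O[Si](C)(C)C)[C@]2(O[Si](C)(C)C)CC[C@H](C(C)(C)CC(=O)OC)C[C@H]2C1(C)C | intermediate (not isolated)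
16 | isopropenyl ketol: C13 isopropenyl axial, cis to C11–H | C=C(C)[C@@H]1CC(=O)[C@]2(O)CC[C@H](C(C)(C)CC(=O)OC)C[C@H]2C1(C)C | intermediate
17 | allylic alcohol: C3 methylidene, C4–OH axial | C=C(C)[C@@H]1CC(=C)[C@]2(O)CC[C@H](C(C)(C)CC(=O)OC)C[C@H]2C1(C)C | intermediate
18 | spiro-epoxy alcohol (precursor of the key step) | C=C(C)[C@@H]1C[C@]2(CO2)[C@]3(O)CC[C@H](C(C)(C)CC(=O)OC)C[C@H]3C1(C)C | intermediate
19 | hydroazulenone with C3 hydroxymethyl (product of the key step) | C=C(C)[C@@H]1C[C@@]2(CO)C(=O)CC[C@H](C(C)(C)CC(=O)OC)C[C@H]2C1(C)C | intermediate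
20 | tert-butyldimethylsilyl ether of 19 | C=C(C)[C@@H]1C[C@@]2(CO[Si](C)(C)C(C)(C)C)C(=O)CC[C@H](C(C)(C)CC(=O)OC)C[C@H]2C1(C)C | intermediate
21 | tricyclic β-diketone (C5–C9 closed) | C=C(C)[C@@H]1C[C@@]2(CO[Si](C)(C)C(C)(C)C)C(=O)[C@H]3C[C@@H](C[C@H]2C1(C)C)C(C)(C)CC3=O | intermediate
22 | geranyl bromide | CC(C)=CCC/C(C)=C/CBr | starting material
23 | C5-geranyl diketone, C2–OTBS | C=C(C)[C@@H]1C[C@@]2(CO[Si](C)(C)C(C)(C)C)C(=O)[C@@]3(C/C=C(\C)CCC=C(C)C)C[C@@H](C[C@H]2C1(C)C)C(C)(C)CC3=O | intermediate
24 | C5-geranyl diketone, C2–OH | C=C(C)[C@@H]1C[C@@]2(CO)C(=O)[C@@]3(C/C=C(\C)CCC=C(C)C)C[C@@H](C[C@H]2C1(C)C)C(C)(C)CC3=O | intermediate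
25 | C5-geranyl diketone, C2 aldehyde | C=C(C)[C@@H]1C[C@@]2(C=O)C(=O)[C@@]3(C/C=C(\C)CCC=C(C)C)C[C@@H](C[C@H]2C1(C)C)C(C)(C)CC3=O | intermediate
26 | aldol (C1–C2 closed; C2 carbinol, configuration not controlled) | C=C(C)[C@@H]1C[C@@]23C(=O)[C@@]4(C/C=C(\C)CCC=C(C)C)C[C@@H](C[C@H]2C1(C)C)C(C)(C)[C@H](C4=O)C3O | intermediate
27 | 2,4,9-trione with C1–H | C=C(C)[C@@H]1C[C@@]23C(=O)[C@@]4(C/C=C(\C)CCC=C(C)C)C[C@@H](C[C@H]2C1(C)C)C(C)(C)[C@H](C4=O)C3=O | intermediate
28 | benzoyl chloride | O=C(Cl)c1ccccc1 | starting material
29 | CNP0110731.1 | C=C(C)[C@@H]1C[C@@]23C(=O)[C@@]4(C/C=C(\C)CCC=C(C)C)C[C@@H](C[C@H]2C1(C)C)C(C)(C)[C@](C(=O)c1ccccc1)(C4=O)C3=O | target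

Total step count: 22. Longest linear sequence: 21 steps (steps 1–3 and 5–22; step 4 is a one-step branch).

Steps most likely to fail

Step 14. The danger is loss of stereoelectronic control: ring A may leave the chair to relieve the syn-axial CH2/isopropenyl and OH/CH3 contacts, so that ionisation at C3 runs ahead of the C11 shift and C5 migration, fluoride capture or attack by the isopropenyl π bond can compete. The fallback sets out from 18 and changes the substrate of the shift from the free carbinol to its silyl ether. The tertiary hydroxyl is silylated with N-(trimethylsilyl)imidazole to the epoxy silyl ether F1. F1 is then treated with TiCl4 in CH2Cl2 at −78 °C, the silyl-ether variant of the epoxide semipinacol shift (Suzuki–Tsuchihashi rearrangement), in which the titanium-bound epoxide opens in concert with the shift pushed by the O–Si donor. The silyl group is lost on aqueous work-up and the route is rejoined at 19.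

Step 5. The danger is low reactivity of the doubly hindered α-bromo enone toward the bulky diene, with diene oligomerisation by the strong Lewis acid or poor facial discrimination. The fallback sets out from 5 and 4 and separates cycloaddition from bromination. Oxazaborolidinium catalysis on the parent enone, with AlBr3 and the (S)-o-tolyl oxazaborolidine from diphenylprolinol, should give the cis-octalone F2. Equilibrating silylation (Me3SiCl, NaI, Et3N, MeCN) should give the more substituted silyl enol ether F3. N-Bromosuccinimide then brominates C4 from the face of C11–H (anti to the axial C12 methyl and to C10), which should give the same cis bromide and rejoin the route at 8.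

Step 22. The danger is slow deprotonation at the congested bridgehead next to the C8 quaternary carbon and slow acyl transfer, which would let the amide base or chloride attack a ketone of the non-enolisable trione (retro-Claisen ring opening). The fallback sets out from 27 and builds the benzoyl group in two stages. Deprotonation with LiTMP and trapping with iodine should give the bridgehead iodide F4. Iodine–magnesium exchange with i-PrMgCl and addition to benzaldehyde should give the bridgehead carbinol F5. Dess–Martin oxidation of F5 rejoins the route at 29.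

Further compounds

F1 | step 14 | trimethylsilyl ether of 18 (C4–OSiMe3) | C=C(C)[C@@H]1C[C@]2(CO2)[C@]3(O[Si](C)(C)C)CC[C@H](C(C)(C)CC(=O)OC)C[C@H]3C1(C)C
F2 | step 5 | cis-octalone (C3 ketone, C4–H cis to C11–H, C6=C7) | COC(=O)CC(C)(C)C1=CC[C@@H]2C(=O)CCC(C)(C)[C@@H]2C1
F3 | step 5 | trimethylsilyl enol ether of F2 (C3=C4) | COC(=O)CC(C)(C)C1=CCC2=C(O[Si](C)(C)C)CCC(C)(C)[C@@H]2C1
F4 | step 22 | C1 bridgehead iodide of 27 | C=C(C)[C@@H]1C[C@@]23C(=O)[C@@]4(C/C=C(\C)CCC=C(C)C)C[C@@H](C[C@H]2C1(C)C)C(C)(C)[C@](I)(C4=O)C3=O
F5 | step 22 | C1 hydroxy(phenyl)methyl trione (carbinol configuration not controlled) | C=C(C)[C@@H]1C[C@@]23C(=O)[C@@]4(C/C=C(\C)CCC=C(C)C)C[C@@H](C[C@H]2C1(C)C)C(C)(C)[C@](C(O)c1ccccc1)(C4=O)C3=O
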